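**Retrosynthetic overview** (key disconnections, listed in the order the bonds are made)
1. Side chain: dienone 1 plus a vinyl unit gives tertiary trienol 2, which carries all ten chain carbons and the future (E)-diene.
2. C3–C1′ bond: methyl orsellinate 3 is C-alkylated by 2 through its allylic bromide 4 to give 5; the C5–prenyl bond then gives 6.
3. Key disconnection, C2–O1: a chiral acid protonates the triene of 6 to pentadienyl cation 7, and the 4-OH closes the ring to (R)-chroman ester 8. This mirrors the presumed biosynthetic ring closure and sets the only stereocentre.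
4. Ester hydrolysis of 8 gives target 9.
5. Ring order: the benzene ring is bought in 3; the dihydropyran ring is the only ring formed, in step 4.

Assumption: in nature the chroman is taken to arise from a 3-geranyl-5-prenylorsellinate whose geranyl chain is desaturated to the 2′,4′,6′-triene, protonated at C2′ and closed at C3′ by the 4-OH; the sense of induction of the chiral acid in step 4 cannot be predicted and must be confirmed on a first run, with the antipodal catalyst used if it is opposite.

**Step 1**
Reactants: 1 (3E)-6-methylhepta-3,5-dien-2-one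
Product: 2 (4E)-3,7-dimethylocta-1,4,6-trien-3-ol (racemic)
Conditions: CH2=CHMgBr (1.2 equiv), THF, −30 → 0 °C; then H2O, 0 °C; used crude, kept cold and acid-free
Reagents that add atoms: vinylmagnesium bromide, C=C[Mg]Br
Why: 1,2-Grignard addition of the uncatalysed vinyl nucleophile to the dienone carbonyl (the reaction type that turns β-ionone into vinyl-β-ionol); the new carbinol centre forms racemic, which is harmless because it becomes sp2 in step 2.

**Step 2**
Reactants: 2 (4E)-3,7-dimethylocta-1,4,6-trien-3-ol, 3 methyl 2,4-dihydroxy-6-methylbenzoate (methyl orsellinate)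
Product: 5 methyl 3-[(2E,4E)-3,7-dimethylocta-2,4,6-trien-1-yl]-2,4-dihydroxy-6-methylbenzoate, via trienyl bromide 4 (not isolated)
Conditions: i. PBr3 (0.35 equiv), Et2O, −30 → −10 °C, cold solution used at once; ii. 3 (1.5 equiv), NaH (1.5 equiv), PhMe, 0 °C → rt, Ar
Reagents that add atoms: none
Why: PBr3 converts the tertiary vinyl carbinol into the rearranged conjugated primary bromide 4 (allylic transposition, as in linalool → geranyl bromide), and the sodium 4-phenoxide of 3 in non-polar toluene undergoes ortho-C-alkylation at C3, the carbon flanked by both oxygens (the reaction type used to C3-geranylate orsellinates); no stereocentre is formed, and any 2′Z isomer is carried on because C2′ becomes sp3 in step 4.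

**Step 3**
Reactants: 5 methyl 3-[(2E,4E)-3,7-dimethylocta-2,4,6-trien-1-yl]-2,4-dihydroxy-6-methylbenzoate
Product: 6 methyl 3-[(2E,4E)-3,7-dimethylocta-2,4,6-trien-1-yl]-2,4-dihydroxy-6-methyl-5-(3-methylbut-2-en-1-yl)benzoate
Conditions: NaH (1.05 equiv), PhMe, 0 °C; prenyl bromide (1.2 equiv), rt → 40 °C, Ar
Reagents that add atoms: prenyl bromide (1-bromo-3-methylbut-2-ene), CC(C)=CCBr
Why: Ortho-C-alkylation of a sodium phenoxide with an allylic bromide in a non-polar solvent: C5 is the only unsubstituted ring carbon and lies ortho to the 4-oxide, so rearomatisation can only give 6; triene and ester do not react with NaH or the bromide at ≤40 °C, and no stereocentre is formed.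

**Step 4**
Reactants: 6 methyl 3-[(2E,4E)-3,7-dimethylocta-2,4,6-trien-1-yl]-2,4-dihydroxy-6-methyl-5-(3-methylbut-2-en-1-yl)benzoate
Product: 8 methyl (2R)-5-hydroxy-2,7-dimethyl-2-[(1E)-4-methylpenta-1,3-dien-1-yl]-8-(3-methylbut-2-en-1-yl)-3,4-dihydro-2H-chromene-6-carboxylate, via pentadienyl cation 7 (not isolated)
Conditions: (R)-3,3′-bis(2,4,6-triisopropylphenyl)-BINOL N-triflylphosphoramide (10 mol %), 4 Å MS, PhMe, −40 °C; Et3N quench at −40 °C; Et3N-deactivated silica
Reagents that add atoms: none
Why: Proposed new method: the chiral N-triflylphosphoramide protonates the triene at its terminus C2′, the only site that gives a cation with two tertiary termini, to form pentadienyl cation 7 as a contact ion pair with the chiral anion, which also hydrogen-bonds the 4-OH; the phenol then closes the six-membered ring at C3′ on one face, setting C2 as R with the 4′E bond retained as the (1E)-diene, while the ester-chelated 2-OH and the isolated prenyl alkene are far less reactive; the closest known reaction types are chiral phosphoramide-catalysed SN1-type intramolecular allylic substitutions by phenols that give 2,2-disubstituted 2H-chromenes through chiral contact ion pairs, and chiral Brønsted-acid-catalysed intramolecular hydroalkoxylation of dienes.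

**Step 5**
Reactants: 8 methyl (2R)-5-hydroxy-2,7-dimethyl-2-[(1E)-4-methylpenta-1,3-dien-1-yl]-8-(3-methylbut-2-en-1-yl)-3,4-dihydro-2H-chromene-6-carboxylate
Product: 9 (2R)-5-hydroxy-2,7-dimethyl-2-[(1E)-4-methylpenta-1,3-dien-1-yl]-8-(3-methylbut-2-en-1-yl)-3,4-dihydro-2H-chromene-6-carboxylic acid
Conditions: NaOH (aq, 10 equiv), MeOH/THF, 60 °C, Ar; then 1 M HCl to pH 3 at 0 °C, immediate extraction
Reagents that add atoms: sodium hydroxide, [Na+].[OH-]
Why: Saponification (BAc2) of the hindered, hydrogen-bonded salicylate ester, as used to finish related chromene and prenyl orsellinic acids; the tertiary allylic aryl ether, the diene and the prenyl group are stable to base, the quaternary stereocentre cannot epimerise, and brief cold acidification avoids C2–O ionisation and decarboxylation.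

**Compound list**
1 | (3E)-6-methylhepta-3,5-dien-2-one | CC(=O)/C=C/C=C(C)C | starting material
2 | (4E)-3,7-dimethylocta-1,4,6-trien-3-ol (racemic) | C=CC(C)(O)/C=C/C=C(C)C | intermediate
3 | methyl 2,4-dihydroxy-6-methylbenzoate (methyl orsellinate) | COC(=O)c1c(C)cc(O)cc1O | starting material
4 | (2E,4E)-1-bromo-3,7-dimethylocta-2,4,6-triene | BrC/C=C(\C)/C=C/C=C(C)C | intermediate
5 | methyl 3-[(2E,4E)-3,7-dimethylocta-2,4,6-trien-1-yl]-2,4-dihydroxy-6-methylbenzoate | COC(=O)c1c(C)cc(O)c(C/C=C(\C)/C=C/C=C(C)C)c1O | intermediate
6 | methyl 3-[(2E,4E)-3,7-dimethylocta-2,4,6-trien-1-yl]-2,4-dihydroxy-6-methyl-5-(3-methylbut-2-en-1-yl)benzoate | COC(=O)c1c(C)c(CC=C(C)C)c(O)c(C/C=C(\C)/C=C/C=C(C)C)c1O | intermediate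
7 | pentadienyl cation from C2′-protonation of 6, ion-paired with the phosphoramide anion | COC(=O)c1c(C)c(CC=C(C)C)c(O)c(CC[C+](C)/C=C/C=C(C)C)c1O | intermediate
8 | methyl (2R)-5-hydroxy-2,7-dimethyl-2-[(1E)-4-methylpenta-1,3-dien-1-yl]-8-(3-methylbut-2-en-1-yl)-3,4-dihydro-2H-chromene-6-carboxylate | CC(C)=C/C=C/[C@@]1(C)CCc2c(O)c(C(=O)OC)c(C)c(CC=C(C)C)c2O1 | intermediate
9 | (2R)-5-hydroxy-2,7-dimethyl-2-[(1E)-4-methylpenta-1,3-dien-1-yl]-8-(3-methylbut-2-en-1-yl)-3,4-dihydro-2H-chromene-6-carboxylic acid | CC(C)=C/C=C/[C@@]1(C)CCc2c(O)c(C(=O)O)c(C)c(CC=C(C)C)c2O1 | target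

**Step count and risks**
Total steps: 5. Longest linear sequence: 5 (1 → 2 → 5 → 6 → 8 → 9).

The three steps most likely to fail:

Step 4 (enantioselective triene cyclisation). The reaction is unprecedented in this exact form, so both the level and the sense of induction are unknown. The product ether can re-ionise and racemise if the acid is not quenched cold. The 2-OH could compete for ring closure. Fallback: give up catalyst control and resolve. Setting out from 6, an achiral acid (diphenyl phosphate, 5 mol %, PhMe, −20 °C) closes the ring to the racemic ester methyl (2RS)-5-hydroxy-2,7-dimethyl-2-[(1E)-4-methylpenta-1,3-dien-1-yl]-8-(3-methylbut-2-en-1-yl)-3,4-dihydro-2H-chromene-6-carboxylate F1. Preparative chiral SFC then gives 8, where the route is rejoined. The unwanted antipode, methyl (2S)-5-hydroxy-2,7-dimethyl-2-[(1E)-4-methylpenta-1,3-dien-1-yl]-8-(3-methylbut-2-en-1-yl)-3,4-dihydro-2H-chromene-6-carboxylate F2, is re-racemised with the same acid through reversible C2–O ionisation and recycled.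

Step 2 (C3-alkylation with the labile trienyl bromide). Bromide 4 may decompose before it alkylates, and O-alkylation or attack at C5 may compete. Fallback: avoid the bromide and the phenoxide altogether. Setting out from 2 and 3, a Pd/Et3B-promoted dehydrative Tsuji–Trost C-allylation (Pd(PPh3)4 5 mol %, Et3B, THF, 25–40 °C) forms the dienyl-substituted π-allyl palladium directly from the alcohol. The resorcylate C3 attacks its unsubstituted terminus and gives 5, where the route is rejoined. This fallback makes no new compound, F0.

Step 3 (C5-prenylation). O-prenylation or ipso-attack at C3 may outweigh the wanted C5-alkylation. Fallback: deliver the prenyl group by a sigmatropic shift. Setting out from 5, Pd(PPh3)4-catalysed decarboxylative O-alkylation of the free 4-OH with methyl 2-methylbut-3-en-2-yl carbonate (THF, 0 °C) gives the tertiary aryl ether methyl 3-[(2E,4E)-3,7-dimethylocta-2,4,6-trien-1-yl]-2-hydroxy-6-methyl-4-[(2-methylbut-3-en-2-yl)oxy]benzoate F3. Aromatic Claisen rearrangement (PhMe, 100 °C, or Eu(fod)3 cat., 60 °C) then moves the group to C5, the only free ortho position, with allylic inversion, so it arrives as the normal prenyl group. The route is rejoined at 6.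

**Further compounds**
F1 | step 4 | methyl (2RS)-5-hydroxy-2,7-dimethyl-2-[(1E)-4-methylpenta-1,3-dien-1-yl]-8-(3-methylbut-2-en-1-yl)-3,4-dihydro-2H-chromene-6-carboxylate (racemate) | CC(C)=C/C=C/C1(C)CCc2c(O)c(C(=O)OC)c(C)c(CC=C(C)C)c2O1
F2 | step 4 | methyl (2S)-5-hydroxy-2,7-dimethyl-2-[(1E)-4-methylpenta-1,3-dien-1-yl]-8-(3-methylbut-2-en-1-yl)-3,4-dihydro-2H-chromene-6-carboxylate | CC(C)=C/C=C/[C@]1(C)CCc2c(O)c(C(=O)OC)c(C)c(CC=C(C)C)c2O1
F0 | step 2 | none | none
F3 | step 3 | methyl 3-[(2E,4E)-3,7-dimethylocta-2,4,6-trien-1-yl]-2-hydroxy-6-methyl-4-[(2-methylbut-3-en-2-yl)oxy]benzoate | COC(=O)c1c(C)cc(OC(C)(C)C=C)c(C/C=C(\C)/C=C/C=C(C)C)c1O
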